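If a short-lived intermediate is shared by two nucleophiles that both stand whole in the flask from the start, the number worth carrying is how many times faster one takes it than the other, and time then drops out of the competition: the fraction of the first nucleophile left equals the fraction of the second left, raised to that power.

the same everywhere: first nucleophile 38.4 mM

| flask | starting material | second nucleophile | remark | time |
|---|---|---|---|---|
| elm | 48 mM | 96 mM | run made earlier |  |
| cedar | 32 mM | 96 mM | run made earlier |  |
| alder | 72 mM | 96 mM | run made earlier |  |
| gamma | 48 mM | 96.0 mM | everything together at the start | 4.0 d |
| epsilon | 48 mM (fed, over 3.0 d) | 96.0 mM | all else is in the flask from the start; the feed brings no volume worth counting | 4.0 d |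
| beta | 48 mM | 96.0 mM (fed, over 3.0 d) | all else is in the flask from the start; the feed brings no volume worth counting | 4.0 d |
| zeta | 48 mM | 96.0 mM (in portions, 2, over 3.0 d) | first portion at the start, last at 3.0 d | 4.0 d |

| run | time / d | target / % | starting material / % |
|---|---|---|---|
| elm | 0.333 | 37.7 | 12.6 |
| elm | 0.625 | 42.3 | 0 |
| elm | 1.04 | 38.9 | 0 |
| elm | 2.00 | 38.8 | 0 |
| elm | 4.00 | 36.4 | 0.5 |
| cedar | 0.417 | 41.4 | 7.4 |
| cedar | 1.25 | 40.5 | 1.6 |
| cedar | 2.00 | 38.4 | 0 |
| cedar | 3.00 | 37.7 | 0 |
| cedar | 5.00 | 32.9 | 0 |
| alder | 0.417 | 36.6 | 7.6 |
| alder | 1.25 | 37.2 | 0 |
| alder | 2.00 | 39.0 | 0 |
| alder | 3.00 | 35.3 | 0 |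
| alder | 5.00 | 32.9 | 0.5 |

(scatter of a reading: 1 percentage point)
- a reading or a percentage of target counts all its forms, free or not
- which flask leads in amount of target, in percent of the starting material charged ("all alike" within 1.5 percentage points) (gamma / epsilon / beta / zeta / all alike)
- how much target is there at the end, in percent of the starting material charged: gamma
- how much target is there at the end, in percent of the starting material charged: epsilon
- how much target is there at the end, in percent of the starting material charged: beta
- how much target is there at the end, in percent of the starting material charged: zeta

I read the loss of starting material first: it gave 6.22 d⁻¹ in elm and 6.24 d⁻¹ in cedar, whatever the load, so I took its first-order activation as the rate-limiting step, with a half-life of 0.111 d. In elm at 0.625 d, with starting material reading 0 % and target 42.3 %, I assigned the remainder to the second nucleophile and got 2.21, a reading that carries the scatter, as the capture ratio, the selectivity factor of first over second nucleophile at equal concentration.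

Gamma repeats elm, so I expected about 36.4 % there, and epsilon nearby, since its nucleophiles stand at the same charges. I ran beta in slow motion. In its first half-life the feed had brought 3.57 mM of second nucleophile against 38.4 mM of first, so the first took nearly all of the intermediate. In the middle of beta the first nucleophile drained while the feed went on. At the end of capture, the first nucleophile being limiting, target in beta stood below 80.0 %. Taking off elm's slow loss of 5.9 percentage points left me 74.1 % for beta.

The forecast chose beta, with 35.5 % for gamma, 37 % for epsilon, 66 % for beta and 48 % for zeta, reasoning that in beta “little second nucleophile is present during the fast consumption”. It used a relative reactivity of 1.9 where I read 2.21, and its beta differs from mine.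

The flasks gave beta as leader, with gamma 36.1 %, epsilon 36.5 %, beta 72.2 % and zeta 50.7 %.

    starting material → intermediate (k = 7.07 × 10⁻⁵ s⁻¹)
    first nucleophile + intermediate → target (k = 0.0835 M⁻¹ s⁻¹)
    target → over-reaction product (k = 4.24 × 10⁻⁶ s⁻¹)
    second nucleophile + intermediate → other capture product (k = 0.0371 M⁻¹ s⁻¹)
    crystals ⇌ target, rate k5*(cs5 - [target]) while solid is left; crystals form when [target] > cs5 (solubility = 2.10 mM, k = 0.00150 s⁻¹)
    starting material + intermediate → side product (k = 6.67 × 10⁻⁵ M⁻¹ s⁻¹)

Raised to the power 2.21, the 71.3 % of its charge of second nucleophile left in gamma gave 47.4 % of the first, and gamma held 46.7 %. The neighbouring flask is gamma with 24 mM of second nucleophile, charged at the start. The 39.9 % of its charge of second nucleophile left in this neighbour gave 13.1 % of the first, and the neighbour held 12.7 %. The first nucleophile used in the neighbour came to 69.9 % of the starting material charged, and the neighbour stood with 6.57 % of over-reaction product and 63.3 % of target.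

The earlier runs and the new flask were computed for substances that don't exist; noise was put on by code.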